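**Assumptions.** (i) The natural 1-acyloxy configuration (O trans to the C8–C9 bond) is obtained in Step 13 under anomeric control. (ii) The racemic silyl-acetal pyranone 3 is resolved by catalyst control in Step 3, so the maximum yield there is 50%.

## Retrosynthetic overview
- The target comes from a late-stage E→Z photoisomerisation of the cinnamate, preceded by C10 cinnamoylation and C1 lactol isovaleroylation on a silyl-protected enol-ether core.
- The C7/C8 trans-diol and C10 come from an enoate (C7=C8–CO2Et), by convex-face epoxidation followed by a reductive-opening/hydroxylation sequence.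
- The cis-fused cyclopentene comes from a phosphine-catalysed [3+2] of an allenoate onto the enone C5=C9 of a pyranone. That pyranone, with its C1 acetal and C4 ketone, comes from dearomative Achmatowicz ring expansion of furfuryl alcohol.
- The C4 ketone becomes the C3=C4(C11) enol ether by enol triflation and Stille coupling.
- Ring order: the pyran ring is formed first (Achmatowicz), then the cyclopentane ([3+2]).

## Route

**Step 1**
Reactants: 1 furfuryl alcohol
Product: 2 6-hydroxy-2H-pyran-3(6H)-one (racemic anomeric mixture)
Conditions: NBS, NaHCO3, NaOAc·3H2O, THF/H2O 4:1, 0 °C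
Reagents that add atoms: water, O
Why: Achmatowicz oxidative ring expansion dearomatises the furan and sets up the C1 acetal, C4 ketone and C5=C9 enone; the only stereocentre (C1) is racemic.

**Step 2**
Reactants: 2
Product: 3 6-(triethylsilyloxy)-2H-pyran-3(6H)-one
Conditions: TESCl, imidazole, CH2Cl2/DMF, 0 °C
Reagents that add atoms: chlorotriethylsilane, CC[Si](Cl)(CC)CC
Why: The lactol becomes a silyl acetal that tolerates phosphine, base and hydride, and it can later be removed selectively in the presence of TBS ethers.

**Step 3**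
Reactants: 3 and 4 (ethyl buta-2,3-dienoate)
Product: 5 cis-fused cyclopenta[c]pyranone carrying the C7=C8–CO2Et enoate
Conditions: chiral phosphepine catalyst (10 mol%), CH2Cl2, rt, 48 h
Reagents that add atoms: none
Why: Proposed new method: the phosphine–allenoate zwitterion adds through its α-carbon to the enone β-carbon C9, anti to the C1–OTES group, and the resulting C5 enolate closes onto the vinylphosphonium (C5–C6 bond).
- Mechanistic reasoning: this cis-fuses the two rings and puts the alkene at C7=C8 with the ester on C8, which fixes C5 and C9.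
- Closest known reaction: Lu/Fu phosphine-catalysed [3+2] of allenoates with enones.
- The chiral phosphine resolves the racemic 3 kinetically by favouring one enantiomer.

**Step 4**
Reactants: 5
Product: 6 enol triflate (C3=C4–OTf)
Conditions: KHMDS, THF, −78 °C; then PhNTf2
Reagents that add atoms: PhNTf2, O=S(=O)(C(F)(F)F)N(c1ccccc1)S(=O)(=O)C(F)(F)F
Why: Kinetic enolisation occurs at the less hindered, oxygen-flanked C3–H2 rather than the ring-fusion C5–H, so the stereocentres are untouched.

**Step 5**
Reactants: 6 and 7 (tributyl[(TBS-oxy)methyl]stannane)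
Product: 8 C11-silyloxymethyl enol ether
Conditions: Pd(PPh3)4, CuI, LiCl, DMF, 60 °C
Reagents that add atoms: none
Why: Stille coupling of the vinyl triflate with the α-silyloxymethylstannane installs C11 and creates the iridoid C3=C4 enol ether.

**Step 6**
Reactants: 8
Product: 9 α,β-epoxy ester (7,8-epoxide on the convex face)
Conditions: 30% H2O2, LiOH, THF/H2O, 0 °C
Reagents that add atoms: hydrogen peroxide, OO
Why: Weitz–Scheffer nucleophilic epoxidation leaves the electron-rich enol ether untouched. Hydroperoxide attacks C7 from the convex face (the face of H5 and H9), which sets the C7–O configuration.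

**Step 7**
Reactants: 9
Product: 10 7,8-dihydroxy ester (C7–OH up, C8–OH down, CO2Et up)
Conditions: SmI2 (2.3 equiv), THF, −78 °C; then 2-(phenylsulfonyl)-3-phenyloxaziridine, −78 → 0 °C
Reagents that add atoms: Davis oxaziridine, O=S(=O)(c1ccccc1)N1OC1c1ccccc1
Why: Proposed new method: SmI2 cleaves the α C–O bond of the epoxy ester to give a Sm(III) ester enolate with the C7 Sm-alkoxide retained.
- Mechanistic reasoning: the oxaziridine then hydroxylates C8 anti to the bulky C7 alkoxide, giving the trans-diol.
- Closest known reactions: Molander's SmI2 opening of epoxy esters and Seebach-type hydroxylation of β-oxido ester enolates.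
- Net result: formal anti-hydration of the epoxide with inversion at C8, which sets the last ring stereocentre.

**Step 8**
Reactants: 10
Product: 11 C7-OTBS ether
Conditions: TBSOTf, 2,6-lutidine, CH2Cl2, −78 °C
Reagents that add atoms: tert-butyldimethylsilyl triflate, C[Si](C)(C(C)(C)C)OS(=O)(=O)C(F)(F)F
Why: Silylation is selective for the secondary C7–OH over the tertiary C8–OH, so the later acylations are regioselective; no stereocentre is affected.

**Step 9**
Reactants: 11
Product: 12 C10 primary alcohol
Conditions: LiAlH4, THF, 0 °C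
Reagents that add atoms: none
Why: Hydride reduction of the ester gives the neopentyl CH2OH (C10); the silyl acetal, enol ether and TBS ethers survive, and C8 is quaternary so nothing epimerises.

**Step 10**
Reactants: 13 (E)-p-coumaric acid
Product: 14 (E)-4-(TBS-oxy)cinnamic acid
Conditions: TBSCl (2.5 equiv), imidazole, DMF; then aqueous citric acid/THF to hydrolyse the silyl ester
Reagents that add atoms: tert-butyldimethylchlorosilane, C[Si](C)(C(C)(C)C)Cl
Why: The phenol is protected as a silyl ether while the carboxylic acid is freed for coupling.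

**Step 11**
Reactants: 12 and 14
Product: 15 C10 (E)-cinnamate
Conditions: EDC·HCl, DMAP, CH2Cl2, 0 °C → rt
Reagents that add atoms: none
Why: Steglich esterification occurs at the only free primary alcohol; the tertiary C8–OH is unreactive.

**Step 12**
Reactants: 15
Product: 16 C1 lactol (anomeric mixture)
Conditions: HF·pyridine, pyridine, THF, 0 °C, 20 min
Reagents that add atoms: none
Why: The anomeric silyl acetal is far more labile than the TBS ethers; C1 equilibrates through ring–chain tautomerism.

**Step 13**
Reactants: 16
Product: 17 1-O-isovaleryl acylal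
Conditions: isovaleryl chloride, pyridine, DMAP (cat.), CH2Cl2, −20 °C
Reagents that add atoms: isovaleryl chloride, CC(C)CC(=O)Cl
Why: Acylation of the anomeric alkoxide is assumed to give the anomerically favoured 1-acyloxy isomer, with the acyloxy group trans to the C8–C9 bond as in the target; this sets C1.

**Step 14**
Reactants: 17
Product: 18 (E)-cinnamate of luzonoid D
Conditions: HF·pyridine, pyridine, THF, 0 °C → rt
Reagents that add atoms: none
Why: Fluoride removes the C7, C11 and phenol TBS groups; the acylal, enol ether and cinnamate survive buffered HF.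

**Step 15**
Reactants: 18
Product: 19 luzonoid D (Z-coumarate)
Conditions: hν (350 nm), MeCN, rt; then preparative HPLC
Reagents that add atoms: none
Why: Photostationary E→Z cinnamate isomerisation, followed by separation of the Z isomer; no stereocentre is affected.

## Compound list
1 | furfuryl alcohol | OCc1ccco1 | starting material
2 | 6-hydroxy-2H-pyran-3(6H)-one | O=C1COC(O)C=C1 | intermediate
3 | 6-(triethylsilyloxy)-2H-pyran-3(6H)-one | CC[Si](CC)(CC)OC1OCC(=O)C=C1 | intermediate
4 | ethyl buta-2,3-dienoate | C=C=CC(=O)OCC | starting material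
5 | bicyclic keto-enoate | CC[Si](CC)(CC)O[C@@H]1OCC(=O)[C@H]2CC=C(C(=O)OCC)[C@@H]12 | intermediate
6 | enol triflate | CC[Si](CC)(CC)O[C@@H]1OC=C(OS(=O)(=O)C(F)(F)F)[C@H]2CC=C(C(=O)OCC)[C@@H]12 | intermediate
7 | tributyl[(TBS-oxy)methyl]stannane | CCCC[Sn](CCCC)(CCCC)CO[Si](C)(C)C(C)(C)C | starting material
8 | C11-silyloxymethyl enol ether | CC[Si](CC)(CC)O[C@@H]1OC=C(CO[Si](C)(C)C(C)(C)C)[C@H]2CC=C(C(=O)OCC)[C@@H]12 | intermediate
9 | epoxy ester | CC[Si](CC)(CC)O[C@@H]1OC=C(CO[Si](C)(C)C(C)(C)C)[C@H]2C[C@@H]3O[C@]3(C(=O)OCC)[C@@H]12 | intermediate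
10 | 7,8-dihydroxy ester | CC[Si](CC)(CC)O[C@@H]1OC=C(CO[Si](C)(C)C(C)(C)C)[C@H]2C[C@H](O)[C@](O)(C(=O)OCC)[C@@H]12 | intermediate
11 | C7-OTBS ester | CC[Si](CC)(CC)O[C@@H]1OC=C(CO[Si](C)(C)C(C)(C)C)[C@H]2C[C@H](O[Si](C)(C)C(C)(C)C)[C@](O)(C(=O)OCC)[C@@H]12 | intermediate
12 | C10 primary alcohol | CC[Si](CC)(CC)O[C@@H]1OC=C(CO[Si](C)(C)C(C)(C)C)[C@H]2C[C@H](O[Si](C)(C)C(C)(C)C)[C@](O)(CO)[C@@H]12 | intermediate
13 | (E)-p-coumaric acid | O=C(O)/C=C/c1ccc(O)cc1 | starting material
14 | (E)-4-(TBS-oxy)cinnamic acid | O=C(O)/C=C/c1ccc(O[Si](C)(C)C(C)(C)C)cc1 | intermediate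
15 | C10 (E)-cinnamate | CC[Si](CC)(CC)O[C@@H]1OC=C(CO[Si](C)(C)C(C)(C)C)[C@H]2C[C@H](O[Si](C)(C)C(C)(C)C)[C@](O)(COC(=O)/C=C/c3ccc(O[Si](C)(C)C(C)(C)C)cc3)[C@@H]12 | intermediate
16 | C1 lactol (C1 unspecified) | OC1OC=C(CO[Si](C)(C)C(C)(C)C)[C@H]2C[C@H](O[Si](C)(C)C(C)(C)C)[C@](O)(COC(=O)/C=C/c3ccc(O[Si](C)(C)C(C)(C)C)cc3)[C@@H]12 | intermediate
17 | 1-O-isovaleryl tris-TBS compound | CC(C)CC(=O)O[C@@H]1OC=C(CO[Si](C)(C)C(C)(C)C)[C@H]2C[C@H](O[Si](C)(C)C(C)(C)C)[C@](O)(COC(=O)/C=C/c3ccc(O[Si](C)(C)C(C)(C)C)cc3)[C@@H]12 | intermediate
18 | (E)-cinnamate of luzonoid D | CC(C)CC(=O)O[C@@H]1OC=C(CO)[C@H]2C[C@H](O)[C@](O)(COC(=O)/C=C/c3ccc(O)cc3)[C@@H]12 | intermediate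
19 | luzonoid D | CC(C)CC(=O)O[C@@H]1OC=C(CO)[C@H]2C[C@H](O)[C@](O)(COC(=O)/C=C\c3ccc(O)cc3)[C@@H]12 | target

## Totals
- Total steps: 15 (Step 10 is a side preparation of the acyl donor).
- Longest linear sequence: 14 steps, from furfuryl alcohol to luzonoid D.

## Three steps most likely to fail
1. **Step 3** (phosphine [3+2] on a hindered, β-substituted silyloxy pyranone, combined with resolution). Fallback: a stepwise annulation.
   - Add the Grignard from 2-bromo-3-(TBS-oxy)propene to 3 under Cu catalysis at C9, anti to OTES.
   - Trap the enolate with allyl bromide at C5 and epimerise to the cis-fused isomer.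
   - Close the ring by RCM to the C7=C8 cyclopentene carrying CH2OTBS as C10.
   - Then form the diol by a vanadyl-directed convex epoxidation and hydrolytic opening at C8.
2. **Step 7** (one-pot reductive epoxide opening and enolate hydroxylation; face selectivity, and the oxaziridine is consumed by excess SmI2). Fallback: change the order.
   - Ketalise the C4 ketone of 5 and reduce the ester to the allylic alcohol.
   - Perform a Prévost anti-dihydroxylation of the C7=C8 alkene (I2, PhCO2Ag, dry solvent) before the triflation and Stille steps.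
3. **Step 13** (anomeric acylation: wrong anomer, or acid sensitivity of the enol ether/acylal; Step 14 fluoride desilylation shares the acylal-stability risk). Fallback: enzymatic acylation of lactol 16 with vinyl isovalerate (CAL-B, neutral conditions), followed by buffered TBAF/AcOH desilylation.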